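1. At 8.00 d, the last reading of each run, I turned percent into molar. Monday's reading came to 0.204 M of target and Thursday's to 0.203 M, from charges of 0.64 M and 1.8 M.

| flask | solid substrate | remark | time |
|---|---|---|---|
| Monday's | 0.64 M | run made earlier |  |
| Tuesday's | 0.91 M | run made earlier |  |
| Thursday's | 1.8 M | run made earlier |  |
| maple | 1.5 M |  | 50 d |
| birch | 0.50 M |  | 12 d |

- Monday's (time / d: target / %): 0.625: 0.7; 1.67: 5.5; 4.00: 14.7; 8.00: 31.9
- Tuesday's (time / d: target / %): 2.00: 4.0; 4.00: 10.3; 6.00: 16.2; 8.00: 21.5
- Thursday's (time / d: target / %): 1.04: 0.9; 3.00: 3.1; 5.00: 5.9; 8.00: 11.3

(each reading ± 0.5 percentage points)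

- solid, in amounts per volume of the solution: solid substrate
- the numbers in the tables scatter with a standard deviation of 0.5 percentage points
- at the start none of the solid substrate is in solution
- what has only dissolved of solid substrate counts as not reacted

- which one finishes higher in amount of target, in percent of the solid substrate charged ("neither" within 2 percentage points) (maple / birch / neither)
- amount of target at the end, in percent of the solid substrate charged, maple
- amount of target at the end, in percent of the solid substrate charged, birch

2. Thursday's first and last readings gave 0.0269 M d⁻¹. I called this the target flow: the molar target gained per day while solid stands. Monday's readings gave 0.0267 M d⁻¹, so I took the flow as independent of the charge.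

3. Thursday's line reached zero target at 0.438 d, and I counted the flow from there.

4. I opened the ledger on the solid substrate, the limiting reagent. Birch was charged 0.50 M. Its target entry at 12 d was 0.311 M, or 62.2 %. That left 0.189 M in an unread entry.

5. Maple was charged 1.5 M. Its target entry at 50 d was 1.33 M, or 88.7 %, which left 0.170 M unread.

6. The readings stopped at 8.00 d, so the birch entry stretched them 1.50 times and the maple entry 6.25 times. I still committed to maple.

7. The forecast also said maple, with maple at 86 % (79 % to 92 %) and birch at 59 % (54 % to 64 %), both below my entries, and its ground was this: “the amount formed doesn't depend on charge”.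

8. The flasks gave 35.3 % for maple and 46.5 % for birch, so birch finished higher.

    starting material ⇌ target (K = 8.70, k = 3.50 × 10⁻⁴ min⁻¹)
    target ⇌ isomer of the product A (K = 0.890, k = 3.70 × 10⁻⁴ min⁻¹)
    isomer of the product A ⇌ isomer of the product B (K = 3.10, k = 2.10 × 10⁻⁵ min⁻¹)
    solid substrate ⇌ starting material, rate k4*(cs4 - [starting material]) while solid is left; crystals form when [starting material] > cs4 (solubility = 0.270 M, k = 2.30 × 10⁻⁴ min⁻¹)

9. In birch at 6.00 d, with 28.1 % still solid, the flow gave 29.9 % and the flask held 29.6 %; at 12.0 d, with 0 % solid, my entry stood 16 percentage points above the flask. In birch, target passed to isomer of the product A with a forward half-life of 1.3 d, far shorter than the 17.3 d relaxation half-life between the isomers, and at 12.0 d that flask held 38.0 % of isomer of the product A.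

10. The same birch charge read at 3.0 d still had 60.0 % solid, so I used the flow, and it gave 13.8 %. That neighbour flask held 13.8 % of target.

The runs are calculated for an exercise, and the scatter is random.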